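**Retrosynthetic overview**
1. Target 10 ⇒ triol 8 by O-prenylation of both phenols in one operation (the benzylic OH stays free).
2. Ring-B phenol of 8 ⇒ aldehyde 6 by Baeyer–Villiger oxidation; the formyl group first activates the SNAr and then becomes the oxygen.
3. Key C–C bond: Ar–CH2OH of 6 ⇒ aryl bromide 5 + a hydroxymethyl-anion equivalent (Bu3SnCH2OH). Both carbons are normally electrophilic, and the coupling is run on the unprotected aldehyde/phenol diaryl ether.
4. Diaryl ether of 5 ⇒ SNAr of benzoate 4 on fluoroaldehyde 3, which comes from phenol 1 by deoxyfluorination.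
5. No ring is formed: ring B is bought as 1 and ring A as 4.

Assumption: the target SMILES has no stereocentre and no E/Z-isomeric double bond, so no stereocontrol is needed; 1 and 4 are taken as purchasable.

**Step 1**
Reactants: 1 3-bromo-2-hydroxy-5-methoxybenzaldehyde
Product: 3 3-bromo-2-fluoro-5-methoxybenzaldehyde, via aryl fluorosulfonate 2 (not isolated)
Conditions: SO2F2 (1 atm), NMe4F (3 equiv), DMF, rt → 80 °C
Reagents that add atoms: tetramethylammonium fluoride, C[N+](C)(C)C.[F-] (the fluorine of 3); sulfuryl fluoride, O=S(=O)(F)F (the SO2F group of 2)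
Why: Phenol deoxyfluorination through an aryl fluorosulfonate: the phenoxide is sulfonylated by SO2F2 and fluoride then displaces fluorosulfate in an SNAr-type ipso substitution activated by the ortho-formyl and ortho-bromo groups, so fluorine ends up exactly where the purchased phenol had its oxygen.

**Step 2**
Reactants: 3 3-bromo-2-fluoro-5-methoxybenzaldehyde; 4 methyl 2,6-dihydroxy-4-methylbenzoate (1.5 equiv)
Product: 5 methyl 2-(2-bromo-6-formyl-4-methoxyphenoxy)-6-hydroxy-4-methylbenzoate
Conditions: Cs2CO3, DMSO, 90 °C
Reagents that add atoms: none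
Why: Nucleophilic aromatic substitution (SNAr): the fluorine is activated by the ortho-formyl group and is a far better SNAr leaving group than bromine, and the symmetric diol 4 in excess gives a single mono-aryl ether whose remaining OH is hydrogen-bonded to the ester.

**Step 3**
Reactants: 5 methyl 2-(2-bromo-6-formyl-4-methoxyphenoxy)-6-hydroxy-4-methylbenzoate
Product: 6 methyl 2-[2-formyl-6-(hydroxymethyl)-4-methoxyphenoxy]-6-hydroxy-4-methylbenzoate
Conditions: Bu3SnCH2OH (1.5 equiv), Pd(PPh3)4 (5 mol %), 1,4-dioxane, 90 °C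
Reagents that add atoms: (tributylstannyl)methanol, CCCC[Sn](CCCC)(CCCC)CO
Why: Kosugi–Migita–Stille cross-coupling with (tributylstannyl)methanol as a hydroxymethyl-anion (d1) equivalent joins the aryl bromide carbon and the carbinol carbon, both normally electrophilic, under neutral conditions that spare the aldehyde, phenol and ester, whereas an aryllithium/formaldehyde sequence would attack the neighbouring ester.

**Step 4**
Reactants: 6 methyl 2-[2-formyl-6-(hydroxymethyl)-4-methoxyphenoxy]-6-hydroxy-4-methylbenzoate
Product: 8 methyl 2-hydroxy-6-[2-hydroxy-6-(hydroxymethyl)-4-methoxyphenoxy]-4-methylbenzoate, via aryl formate 7 (not isolated)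
Conditions: mCPBA, CH2Cl2, 0 °C → rt; then Et3N (cat.), MeOH, rt
Reagents that add atoms: 3-chloroperoxybenzoic acid (mCPBA), O=C(OO)c1cccc(Cl)c1 (the inserted oxygen)
Why: Baeyer–Villiger (Dakin-type) oxidation of an ortho-aryloxybenzaldehyde: the electron-rich aryl group migrates to oxygen to give formate 7, which mild methanolysis cleaves to the phenol, and the ring is more electron-rich with CH2OH than with Br, which is why the coupling precedes this step.

**Step 5**
Reactants: 8 methyl 2-hydroxy-6-[2-hydroxy-6-(hydroxymethyl)-4-methoxyphenoxy]-4-methylbenzoate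
Product: 10 methyl 2-[2-(hydroxymethyl)-4-methoxy-6-(3-methylbut-2-enyloxy)phenoxy]-4-methyl-6-(3-methylbut-2-enyloxy)benzoate (target), via mono-prenyl ether 9 (not isolated)
Conditions: prenyl bromide (2.5 equiv), K2CO3 (3 equiv), DMF, rt → 50 °C
Reagents that add atoms: prenyl bromide (1-bromo-3-methylbut-2-ene), CC(C)=CCBr
Why: Williamson ether synthesis: carbonate deprotonates only the two phenols and not the benzylic alcohol, so prenyl bromide O-alkylates first the free ring-B phenol and then the hydrogen-bonded ring-A phenol by SN2.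

**Compound list**
1 | 3-bromo-2-hydroxy-5-methoxybenzaldehyde | O=Cc1cc(OC)cc(Br)c1O | starting material
2 | 2-bromo-6-formyl-4-methoxyphenyl fluorosulfonate | O=Cc1cc(OC)cc(Br)c1OS(=O)(=O)F | intermediate (not isolated)
3 | 3-bromo-2-fluoro-5-methoxybenzaldehyde | O=Cc1cc(OC)cc(Br)c1F | intermediate
4 | methyl 2,6-dihydroxy-4-methylbenzoate | COC(=O)c1c(O)cc(C)cc1O | starting material
5 | methyl 2-(2-bromo-6-formyl-4-methoxyphenoxy)-6-hydroxy-4-methylbenzoate | COC(=O)c1c(O)cc(C)cc1Oc1c(Br)cc(OC)cc1C=O | intermediate
6 | methyl 2-[2-formyl-6-(hydroxymethyl)-4-methoxyphenoxy]-6-hydroxy-4-methylbenzoate | COC(=O)c1c(O)cc(C)cc1Oc1c(CO)cc(OC)cc1C=O | intermediate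
7 | methyl 2-[2-(formyloxy)-6-(hydroxymethyl)-4-methoxyphenoxy]-6-hydroxy-4-methylbenzoate | COC(=O)c1c(O)cc(C)cc1Oc1c(CO)cc(OC)cc1OC=O | intermediate (not isolated)
8 | methyl 2-hydroxy-6-[2-hydroxy-6-(hydroxymethyl)-4-methoxyphenoxy]-4-methylbenzoate | COC(=O)c1c(O)cc(C)cc1Oc1c(CO)cc(OC)cc1O | intermediate
9 | methyl 2-hydroxy-6-[2-(hydroxymethyl)-4-methoxy-6-(3-methylbut-2-enyloxy)phenoxy]-4-methylbenzoate | COC(=O)c1c(O)cc(C)cc1Oc1c(CO)cc(OC)cc1OCC=C(C)C | intermediate (not isolated)
10 | methyl 2-[2-(hydroxymethyl)-4-methoxy-6-(3-methylbut-2-enyloxy)phenoxy]-4-methyl-6-(3-methylbut-2-enyloxy)benzoate | COC(=O)c1c(OCC=C(C)C)cc(C)cc1Oc1c(CO)cc(OC)cc1OCC=C(C)C | target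

**Step count and risks**
Total steps: 5. Longest linear sequence: 5 (1 → 3 → 5 → 6 → 8 → 10); compound 4 is bought.

The three steps most likely to fail:

Step 3, the key C–C coupling. The bromide of 5 is ortho to a bulky aryloxy group, transfer of the α-hydroxyalkyl group from tin is slow, and butyl transfer or Pd-mediated cyclisation onto ring A can compete. The fallback keeps the same bond construction but moves it to an easier substrate. It sets out from compound 3, whose bromide is unhindered and activated by the ortho fluorine. Compound 3 is coupled with Bu3SnCH2OH (Pd(PPh3)4, dioxane, 80 °C) to give 2-fluoro-3-(hydroxymethyl)-5-methoxybenzaldehyde F8. SNAr of F8 with benzoate 4 (K2CO3, DMF, 90 °C; the carbonate deprotonates the phenol but not the benzylic alcohol) then comes back to the route at compound 6.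

Step 2, the SNAr. The fluorine of 3 sits between two ortho substituents and is deactivated by the para-methoxy group, and the phenoxide of 4 is a weak, hydrogen-bonded nucleophile. The fallback forms the C–O bond on a non-aromatic electrophile and aromatises afterwards. It sets out from compound 1, used as the nucleophile. Methyl 4-methyl-2,6-dioxocyclohexane-1-carboxylate F5 (known; bought or made from dimethyl malonate and pent-3-en-2-one with NaOMe) is converted with oxalyl chloride/cat. DMF into the vinylogous acid chloride methyl 2-chloro-4-methyl-6-oxocyclohex-1-ene-1-carboxylate F6 (racemic). Addition–elimination of the phenoxide of 1 (K2CO3, MeCN) gives methyl 2-(2-bromo-6-formyl-4-methoxyphenoxy)-4-methyl-6-oxocyclohex-1-ene-1-carboxylate F7 (racemic). Dehydrogenation with DDQ (dioxane, 80 °C) aromatises ring A and comes back to the route at compound 5, bypassing compound 3.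

Step 1, the deoxyfluorination. The para-methoxy group slows the fluoride displacement and the aldehyde must tolerate basic fluoride. As step 1 is the first step, the fallback cannot branch from an earlier compound of the route; it replaces compound 1 and builds the aryl fluoride before the aldehyde. Purchased 2,6-dibromo-4-methoxyaniline F1 is diazotised (NaNO2, HBF4, 0 °C) to 2,6-dibromo-4-methoxybenzenediazonium tetrafluoroborate F2. Thermolysis (Balz–Schiemann) gives the symmetric 1,3-dibromo-2-fluoro-5-methoxybenzene F3. Mono bromine–magnesium exchange (i-PrMgCl·LiCl, THF, −40 °C) gives (3-bromo-2-fluoro-5-methoxyphenyl)magnesium chloride F4, and quenching with DMF comes back to the route at compound 3. The symmetry of F3 makes the regiochemistry unambiguous.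

**Further compounds**
F1 | step 1 | 2,6-dibromo-4-methoxyaniline | COc1cc(Br)c(N)c(Br)c1
F2 | step 1 | 2,6-dibromo-4-methoxybenzenediazonium tetrafluoroborate | COc1cc(Br)c([N+]#N)c(Br)c1.F[B-](F)(F)F
F3 | step 1 | 1,3-dibromo-2-fluoro-5-methoxybenzene | COc1cc(Br)c(F)c(Br)c1
F4 | step 1 | (3-bromo-2-fluoro-5-methoxyphenyl)magnesium chloride | COc1cc(Br)c(F)c([Mg]Cl)c1
F5 | step 2 | methyl 4-methyl-2,6-dioxocyclohexane-1-carboxylate | COC(=O)C1C(=O)CC(C)CC1=O
F6 | step 2 | methyl 2-chloro-4-methyl-6-oxocyclohex-1-ene-1-carboxylate (racemic) | COC(=O)C1=C(Cl)CC(C)CC1=O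
F7 | step 2 | methyl 2-(2-bromo-6-formyl-4-methoxyphenoxy)-4-methyl-6-oxocyclohex-1-ene-1-carboxylate (racemic) | COC(=O)C1=C(Oc2c(Br)cc(OC)cc2C=O)CC(C)CC1=O
F8 | step 3 | 2-fluoro-3-(hydroxymethyl)-5-methoxybenzaldehyde | O=Cc1cc(OC)cc(CO)c1F
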